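**Retrosynthetic overview**

1. The chain is cut at C11=C12 and C11'=C12' (two Wittig olefinations): ring A acetylenic C15 phosphonium salt + C10 dialdehyde gives a C25 piece, which is joined last to the C15 dihydroxy-dienal of the diol end.
2. Ring A is the only ring formed in the route (step 5); the diol ring is bought as β-cyclocitral. Ring A is closed in one operation by a cobalt-catalysed [4+2] union of a 2-silyloxydiene from mesityl oxide (C1–C4) with the methyl-capped triple bond (C5≡C6) of an acyclic enediyne, making C4–C5 and C1–C6.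
3. Enabling feature: ring A is a cyclohexene whose tetrasubstituted C5=C6 is conjugated to C7≡C8 and flanked by C4H2 and quaternary C1(CH3)2, with the C3 carbinol 1,4 to C6. This is the pattern of a 2-oxydiene/1,3-diyne adduct; the C2=C3 silyl enol ether (C3 at ketone level) is the temporary group, removed by hydrolysis and reduction.
4. C3 (R) is fixed after ring formation by lipase resolution; C5' and C6' come from Sharpless epoxidation of β-cyclogeraniol and inverting hydrolysis at C5'.
5. Both end groups and the C10 unit are made or bought separately, so the route is convergent.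

Key step: step 5

Remark: carotenoid numbering is used for atoms (ring A C1–C6, chain C7–C15, primed numbers for the diol half). The Z isomers formed at C11=C12 and C11'=C12' in the Wittig steps are assumed to be brought to E by the usual mild thermal equilibration.

**Route**

Step 1
Reactants: 1 mesityl oxide (4-methylpent-3-en-2-one)
Product: 2 4-methyl-2-(trimethylsilyloxy)penta-1,3-diene
Conditions: LiN(iPr)2, THF, −78 °C; then Me3SiCl, −78 to 0 °C
Reagents that add atoms: chlorotrimethylsilane, C[Si](C)(C)Cl
Why: kinetic deprotonation at the methyl ketone terminus and O-silylation of the cross-conjugated dienolate (silyl enol ether formation) should give the 2-silyloxydiene and not the linearly conjugated isomer.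

Step 2
Reactants: 3 (2E)-3-methylpent-2-en-4-yn-1-ol
Product: 4 tert-butyl(dimethyl){[(2E)-3-methylpent-2-en-4-yn-1-yl]oxy}silane
Conditions: t-BuMe2SiCl, imidazole, DMF, rt
Reagents that add atoms: tert-butyl(chloro)dimethylsilane, CC(C)(C)[Si](C)(C)Cl
Why: standard silylation of a primary allylic alcohol, which protects it through the copper and cobalt steps.

Step 3
Reactants: 4 TBS ether of the enynol
Product: 5 {[(2E)-5-bromo-3-methylpent-2-en-4-yn-1-yl]oxy}(tert-butyl)dimethylsilane
Conditions: N-bromosuccinimide, AgNO3 (cat.), acetone, rt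
Reagents that add atoms: N-bromosuccinimide, O=C1CCC(=O)N1Br
Why: silver-catalysed electrophilic bromination of a terminal alkyne gives the 1-bromoalkyne without touching the trisubstituted alkene.

Step 4
Reactants: 5 bromoalkyne; 6 propyne
Product: 7 tert-butyl(dimethyl){[(2E)-3-methylocta-2-en-4,6-diyn-1-yl]oxy}silane
Conditions: CuCl (cat.), NH2OH·HCl (cat.), n-BuNH2, THF/H2O, 0 °C, propyne in excess
Reagents that add atoms: none
Why: Cadiot–Chodkiewicz coupling of a bromoalkyne with a terminal alkyne gives the unsymmetrical 1,3-diyne, and excess propyne suppresses homocoupling.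

Step 5
Reactants: 2 silyloxydiene; 7 enediyne
Product: 8 tert-butyl(dimethyl)({(2E)-3-methyl-5-[2,6,6-trimethyl-4-(trimethylsilyloxy)cyclohexa-1,4-dien-1-yl]pent-2-en-4-yn-1-yl}oxy)silane
Conditions: CoBr2(dppe) (10 mol %), Zn powder (20 mol %), ZnI2 (20 mol %), CH2Cl2, 25–40 °C, 7 added slowly by syringe pump
Reagents that add atoms: none
Why: Proposed new method: monovalent cobalt generated from CoBr2(dppe), Zn and ZnI2 should bind diene 2 and the methyl-capped C5≡C6 alkyne of 7, join the unsubstituted diene terminus C4 to C5 by oxidative cyclisation to an allyl(vinyl) trivalent-cobalt metallacycle, and close the ring by reductive elimination between C6 and the gem-dimethyl allyl terminus C1, the only terminus that gives a six-membered ring; the closest known reaction type is the cobalt-catalysed neutral Diels–Alder reaction of 2-trimethylsilyloxybuta-1,3-diene with unactivated alkynes and of simple dienes with 1,3-diynes, and the new element is a fully substituted diene terminus that becomes a quaternary carbon. Ring A is closed in an intermolecular [4+2] mode from two acyclic components, and because the first bond forms at the unhindered CH2 terminus the step should not need the strained s-cis geometry that defeats thermal cycloaddition of a 4,4-disubstituted diene with an unactivated diyne. No stereocentre is created and the C9=C10 E geometry is not touched. Regioselectivity (CH2 to the methyl-bearing carbon, CMe2 to the alkynyl-bearing carbon) is secured electronically by the 2-silyloxy group, which makes C4 the nucleophilic terminus and places the oxygen and the conjugating alkynyl group 1,4, and sterically because the slim alkynyl group, not the methyl group, ends up next to the quaternary centre. Chemoselectivity for C5≡C6 over C7≡C8 rests on the small methyl cap versus the branched alkenyl cap, and slow addition of the enediyne to the catalyst and the diene keeps the alkyne concentration low, which should suppress alkyne trimerisation and a second addition. The adduct is a 1,4-diene with C5=C6 already in its final place, the enyne intact, and the C2=C3 silyl enol ether as the latent C3 carbinol.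

Step 6
Reactants: 8 cycloadduct
Product: 10 racemic 4-[(3E)-5-{[tert-butyl(dimethyl)silyl]oxy}-3-methylpent-3-en-1-yn-1-yl]-3,5,5-trimethylcyclohex-3-en-1-ol, via cyclohexenone 9 (not isolated)
Conditions: PPTS (cat.), THF/H2O, 0 °C; then NaBH4, MeOH, −40 °C
Reagents that add atoms: none
Why: kinetic C-protonation of the silyl enol ether at C2 (enol ether hydrolysis) should give the β,γ-unsaturated ketone, and immediate borohydride reduction prevents migration of C5=C6 into conjugation; the carbinol is formed racemic.

Step 7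
Reactants: 10 racemic alcohol
Product: 11 (1R)-4-[(3E)-5-{[tert-butyl(dimethyl)silyl]oxy}-3-methylpent-3-en-1-yn-1-yl]-3,5,5-trimethylcyclohex-3-en-1-yl acetate
Conditions: Amano lipase PS (Burkholderia cepacia), vinyl acetate, t-BuOMe, 30 °C, stopped near half conversion
Reagents that add atoms: vinyl acetate, CC(=O)OC=C
Why: lipase-catalysed kinetic resolution by irreversible transesterification; by the empirical size rule for lipases (the C2 methylene next to quaternary C1 as the large flank) the (R)-alcohol should be acylated, fixing C3 as R, while the (S)-alcohol stays unchanged and is removed by chromatography.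

Step 8
Reactants: 11 (R)-acetate
Product: 13 (1R)-4-[(3E)-5-hydroxy-3-methylpent-3-en-1-yn-1-yl]-3,5,5-trimethylcyclohex-3-en-1-ol, via hydroxy acetate 12 (not isolated)
Conditions: Bu4NF, THF, 0 °C to rt; then K2CO3 (cat.), MeOH, rt
Reagents that add atoms: none
Why: fluoride desilylation followed by base-catalysed methanolysis of the acetate frees both hydroxyls without affecting C3 or the enyne.

Step 9
Reactants: 13 C15 diol
Product: 14 {(2E)-5-[(4R)-4-hydroxy-2,6,6-trimethylcyclohex-1-en-1-yl]-3-methylpent-2-en-4-yn-1-yl}(triphenyl)phosphonium bromide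
Conditions: PPh3·HBr, MeOH/CH2Cl2, 0 °C to rt
Reagents that add atoms: triphenylphosphine hydrobromide, [Br-].[PH+](c1ccccc1)(c1ccccc1)c1ccccc1
Why: acid-mediated substitution of the primary allylic alcohol by triphenylphosphine (phosphonium salt formation) is selective over the secondary homoallylic C3 hydroxyl and should retain the 9E geometry.

Step 10
Reactants: 14 C15 phosphonium bromide; 15 (2E,4E,6E)-2,7-dimethylocta-2,4,6-trienedial (3 equiv)
Product: 16 (3R)-3-hydroxy-7,8-didehydro-12'-apo-β-caroten-12'-al (all-E C25 aldehyde)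
Conditions: NaOMe, MeOH/CH2Cl2, 0 °C to rt; then heptane, 80 °C, no iodine
Reagents that add atoms: none
Why: Wittig olefination forms C11=C12; excess dialdehyde and the lower electrophilicity of the C25 aldehyde should hold the reaction at one olefination, and the hindered 11Z isomer is equilibrated thermally to E.

Step 11
Reactants: 16 C25 aldehyde
Product: 17 (3R)-7,8-didehydro-12'-apo-β-carotene-3,12'-diol
Conditions: NaBH4, MeOH/THF, 0 °C
Reagents that add atoms: none
Why: 1,2-reduction of a conjugated polyenal by borohydride gives the allylic alcohol.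

Step 12
Reactants: 17 C25 alcohol
Product: 18 [(3R)-3-hydroxy-7,8-didehydro-12'-apo-β-caroten-12'-yl](triphenyl)phosphonium bromide
Conditions: PPh3·HBr, MeOH/CH2Cl2, 0 °C to rt
Reagents that add atoms: triphenylphosphine hydrobromide, [Br-].[PH+](c1ccccc1)(c1ccccc1)c1ccccc1
Why: phosphonium salt formation from a polyenyl allylic alcohol, as for retinyl-type alcohols, with phosphine attack at the unhindered primary terminus.

Step 13
Reactants: 19 β-cyclocitral
Product: 20 β-cyclogeraniol, (2,6,6-trimethylcyclohex-1-en-1-yl)methanol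
Conditions: NaBH4, MeOH, 0 °C
Reagents that add atoms: none
Why: borohydride 1,2-reduction of the hindered enal gives the allylic alcohol needed for directed epoxidation.

Step 14
Reactants: 20 β-cyclogeraniol
Product: 21 [(1S,6S)-2,2,6-trimethyl-7-oxabicyclo[4.1.0]heptan-1-yl]methanol
Conditions: Ti(OiPr)4 (10 mol %), L-(+)-diisopropyl tartrate, t-BuOOH, 4 Å sieves, CH2Cl2, −20 °C
Reagents that add atoms: tert-butyl hydroperoxide, CC(C)(C)OO
Why: Sharpless asymmetric epoxidation; the titanium tartrate complex bound to the allylic hydroxyl delivers oxygen to one face of the tetrasubstituted C5'=C6' bond (the same facial sense that gives (2S,3S)-epoxy alcohols from E-allylic alcohols), setting both ring stereocentres.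

Step 15
Reactants: 21 epoxy alcohol
Product: 22 (1R,6S)-2,2,6-trimethyl-7-oxabicyclo[4.1.0]heptane-1-carbaldehyde
Conditions: (n-Pr4N)RuO4 (cat.), N-methylmorpholine N-oxide, 4 Å sieves, CH2Cl2, rt
Reagents that add atoms: none
Why: Ley–Griffith oxidation of an epoxy alcohol to the epoxy aldehyde, which has no α-hydrogen and cannot epimerise.

Step 16
Reactants: 22 epoxy aldehyde; 23 triethyl 3-methyl-4-phosphonobut-2-enoate (commercial E/Z mixture)
Product: 24 ethyl (2E,4E)-3-methyl-5-[(1R,6S)-2,2,6-trimethyl-7-oxabicyclo[4.1.0]heptan-1-yl]penta-2,4-dienoate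
Conditions: LiN(SiMe3)2, THF/DMPU, −78 to 0 °C
Reagents that add atoms: none
Why: Horner–Wadsworth–Emmons olefination with the C5 phosphonate forms C7'=C8' as the E-alkene and brings in C9'=C10' mainly as 2E; the minor 2Z ester is removed by chromatography.

Step 17
Reactants: 24 epoxy dienoate
Product: 25 ethyl (2E,4E)-5-[(1R,2R)-1,2-dihydroxy-2,6,6-trimethylcyclohexyl]-3-methylpenta-2,4-dienoate
Conditions: HClO4 (cat.), THF/H2O, 0 °C to rt
Reagents that add atoms: water, O
Why: acid-catalysed epoxide hydrolysis; water should attack the less hindered C5' with inversion because positive charge at C6' would be conjugated to the electron-poor dienoate and C6' is neopentyl, giving the trans (5'R,6'R) diol with C6' retained.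

Step 18
Reactants: 25 diol dienoate
Product: 26 (2E,4E)-5-[(1R,2R)-1,2-dihydroxy-2,6,6-trimethylcyclohexyl]-3-methylpenta-2,4-dien-1-ol
Conditions: (i-Bu)2AlH (5 equiv), CH2Cl2, −78 to 0 °C; aqueous potassium sodium tartrate work-up
Reagents that add atoms: none
Why: hydride reduction of the conjugated ester to the allylic alcohol under non-acidic conditions, which the tertiary allylic C6' hydroxyl tolerates.

Step 19
Reactants: 26 triol
Product: 27 (2E,4E)-5-[(1R,2R)-1,2-dihydroxy-2,6,6-trimethylcyclohexyl]-3-methylpenta-2,4-dienal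
Conditions: activated MnO2, CH2Cl2, rt
Reagents that add atoms: none
Why: manganese dioxide oxidises only the primary allylic alcohol under neutral conditions and leaves the two tertiary hydroxyls alone.

Step 20
Reactants: 18 C25 phosphonium bromide; 27 C15 dihydroxy-dienal
Product: 28 (3R,5'R,6'R)-7,8-didehydro-5',6'-dihydro-β,β-carotene-3,5',6'-triol (target)
Conditions: NaOMe, MeOH/CH2Cl2, 0 °C to rt; then EtOAc/heptane, 70 °C, no iodine; crystallisation
Reagents that add atoms: none
Why: Wittig olefination forms C11'=C12' under basic conditions that keep the acid-sensitive tertiary allylic diol as the aldehyde partner; no stereocentre is touched and the hindered 11'Z isomer is equilibrated thermally to E.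

**Compound list**

1 | mesityl oxide | CC(C)=CC(C)=O | starting material
2 | 4-methyl-2-(trimethylsilyloxy)penta-1,3-diene | C=C(O[Si](C)(C)C)C=C(C)C | intermediate
3 | (2E)-3-methylpent-2-en-4-yn-1-ol | C#C/C(C)=C/CO | starting material
4 | tert-butyl(dimethyl){[(2E)-3-methylpent-2-en-4-yn-1-yl]oxy}silane | C#C/C(C)=C/CO[Si](C)(C)C(C)(C)C | intermediate
5 | {[(2E)-5-bromo-3-methylpent-2-en-4-yn-1-yl]oxy}(tert-butyl)dimethylsilane | BrC#C/C(C)=C/CO[Si](C)(C)C(C)(C)C | intermediate
6 | propyne | CC#C | starting material
7 | tert-butyl(dimethyl){[(2E)-3-methylocta-2-en-4,6-diyn-1-yl]oxy}silane | CC#CC#C/C(C)=C/CO[Si](C)(C)C(C)(C)C | intermediate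
8 | cycloadduct, ring A 1,4-diene with C3 silyl enol ether | CC1=C(C#C/C(C)=C/CO[Si](C)(C)C(C)(C)C)C(C)(C)C=C(O[Si](C)(C)C)C1 | intermediate
9 | 4-[(3E)-5-{[tert-butyl(dimethyl)silyl]oxy}-3-methylpent-3-en-1-yn-1-yl]-3,5,5-trimethylcyclohex-3-en-1-one | CC1=C(C#C/C(C)=C/CO[Si](C)(C)C(C)(C)C)C(C)(C)CC(=O)C1 | intermediate (not isolated)
10 | racemic 4-[(3E)-5-{[tert-butyl(dimethyl)silyl]oxy}-3-methylpent-3-en-1-yn-1-yl]-3,5,5-trimethylcyclohex-3-en-1-ol | CC1=C(C#C/C(C)=C/CO[Si](C)(C)C(C)(C)C)C(C)(C)CC(O)C1 | intermediate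
11 | (1R)-acetate of 10 | CC1=C(C#C/C(C)=C/CO[Si](C)(C)C(C)(C)C)C(C)(C)C[C@H](OC(C)=O)C1 | intermediate
12 | (1R)-4-[(3E)-5-hydroxy-3-methylpent-3-en-1-yn-1-yl]-3,5,5-trimethylcyclohex-3-en-1-yl acetate | CC1=C(C#C/C(C)=C/CO)C(C)(C)C[C@H](OC(C)=O)C1 | intermediate (not isolated)
13 | (1R)-4-[(3E)-5-hydroxy-3-methylpent-3-en-1-yn-1-yl]-3,5,5-trimethylcyclohex-3-en-1-ol | CC1=C(C#C/C(C)=C/CO)C(C)(C)C[C@H](O)C1 | intermediate
14 | ring A C15 phosphonium bromide | CC1=C(C#C/C(C)=C/C[P+](c2ccccc2)(c2ccccc2)c2ccccc2)C(C)(C)C[C@H](O)C1.[Br-] | intermediate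
15 | (2E,4E,6E)-2,7-dimethylocta-2,4,6-trienedial | O=C/C(C)=C/C=C/C=C(C)/C=O | starting material
16 | (3R)-3-hydroxy-7,8-didehydro-12'-apo-β-caroten-12'-al | CC1=C(C#C/C(C)=C/C=C/C(C)=C/C=C/C=C(C)/C=O)C(C)(C)C[C@H](O)C1 | intermediate
17 | (3R)-7,8-didehydro-12'-apo-β-carotene-3,12'-diol | CC1=C(C#C/C(C)=C/C=C/C(C)=C/C=C/C=C(C)/CO)C(C)(C)C[C@H](O)C1 | intermediate
18 | C25 phosphonium bromide | CC1=C(C#C/C(C)=C/C=C/C(C)=C/C=C/C=C(C)/C[P+](c2ccccc2)(c2ccccc2)c2ccccc2)C(C)(C)C[C@H](O)C1.[Br-] | intermediate
19 | β-cyclocitral | CC1=C(C=O)C(C)(C)CCC1 | starting material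
20 | β-cyclogeraniol | CC1=C(CO)C(C)(C)CCC1 | intermediate
21 | [(1S,6S)-2,2,6-trimethyl-7-oxabicyclo[4.1.0]heptan-1-yl]methanol | OC[C@@]12C(C)(C)CCC[C@]1(C)O2 | intermediate
22 | (1R,6S)-2,2,6-trimethyl-7-oxabicyclo[4.1.0]heptane-1-carbaldehyde | O=C[C@@]12C(C)(C)CCC[C@]1(C)O2 | intermediate
23 | triethyl 3-methyl-4-phosphonobut-2-enoate (E/Z mixture) | CCOC(=O)C=C(C)CP(=O)(OCC)OCC | starting material
24 | ethyl (2E,4E)-3-methyl-5-[(1R,6S)-2,2,6-trimethyl-7-oxabicyclo[4.1.0]heptan-1-yl]penta-2,4-dienoate | CCOC(=O)/C=C(C)/C=C/[C@@]12C(C)(C)CCC[C@]1(C)O2 | intermediate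
25 | ethyl (2E,4E)-5-[(1R,2R)-1,2-dihydroxy-2,6,6-trimethylcyclohexyl]-3-methylpenta-2,4-dienoate | CCOC(=O)/C=C(C)/C=C/[C@@]1(O)C(C)(C)CCC[C@@]1(C)O | intermediate
26 | (2E,4E)-5-[(1R,2R)-1,2-dihydroxy-2,6,6-trimethylcyclohexyl]-3-methylpenta-2,4-dien-1-ol | OC/C=C(C)/C=C/[C@@]1(O)C(C)(C)CCC[C@@]1(C)O | intermediate
27 | (2E,4E)-5-[(1R,2R)-1,2-dihydroxy-2,6,6-trimethylcyclohexyl]-3-methylpenta-2,4-dienal | O=C/C=C(C)/C=C/[C@@]1(O)C(C)(C)CCC[C@@]1(C)O | intermediate
28 | (3R,5'R,6'R)-7,8-didehydro-5',6'-dihydro-β,β-carotene-3,5',6'-triol | CC1=C(C#C/C(C)=C/C=C/C(C)=C/C=C/C=C(C)/C=C/C=C(C)/C=C/[C@@]2(O)C(C)(C)CCC[C@@]2(C)O)C(C)(C)C[C@H](O)C1 | target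

**Step count and risks**

Total steps: 20. Longest linear sequence: 12 steps (steps 2 to 12, then step 20; from 3 to 28).

Step 5 (Proposed new method). What may go wrong: the fully substituted diene terminus may fail to enter the metallacycle, so that alkyne oligomerisation, reaction at the C7≡C8 alkyne or a second addition takes over. Fallback with known chemistry, setting out from 4 and coming back at 11: ring A is taken from the chiral pool instead of being built. Lithiation of 4 (n-BuLi, THF, −78 °C, acetylide in excess) and addition to commercial (4R,6R)-4-hydroxy-2,2,6-trimethylcyclohexanone should give (4R,6R)-1-[(3E)-5-{[tert-butyl(dimethyl)silyl]oxy}-3-methylpent-3-en-1-yn-1-yl]-2,2,6-trimethylcyclohexane-1,4-diol F1 as C1 epimers. Acetylation of the secondary hydroxyl only (Ac2O, pyridine, 0 °C) gives the 4-acetate F2. Dehydration of the tertiary propargylic alcohol (POCl3, pyridine, 60 °C), which can only remove the ring hydrogen at C5, gives 11, and steps 5 to 7 are then not needed.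

Step 7. What may go wrong: poor discrimination of the two enantiomers by the lipase, because the carbinol is flanked by two methylene groups. Fallback, setting out from 10 and coming back at 13: covalent resolution. Esterification of 10 with (S)-methoxy(phenyl)acetic acid (DCC, DMAP, CH2Cl2) gives two diastereomeric esters that are separated by chromatography. The (1R)-ester, (1R)-4-[(3E)-5-{[tert-butyl(dimethyl)silyl]oxy}-3-methylpent-3-en-1-yn-1-yl]-3,5,5-trimethylcyclohex-3-en-1-yl (2S)-methoxy(phenyl)acetate F3, is taken through the conditions of step 8 (Bu4NF; then K2CO3, MeOH) to 13.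

Step 17. What may go wrong: loss of regiocontrol in the epoxide opening (cleavage of the allylic C6'–O bond instead of attack at C5'), which would erode enantiomeric purity or lead to furanoid rearrangement. Fallback, setting out from 22 and coming back at 26: the hydrolysis is done with an alkynyl group on C6', which disfavours positive charge there. Ohira–Bestmann homologation of 22 (dimethyl (1-diazo-2-oxopropyl)phosphonate, K2CO3, MeOH) gives (1S,6S)-1-ethynyl-2,2,6-trimethyl-7-oxabicyclo[4.1.0]heptane F4. Aqueous acid (H2SO4 cat., THF/H2O) should open it at C5' with inversion to (1S,2R)-1-ethynyl-2,6,6-trimethylcyclohexane-1,2-diol F5. Sonogashira coupling (Pd(PPh3)2Cl2, CuI, Et3N, THF) with ethyl (2E)-3-{[(trifluoromethyl)sulfonyl]oxy}but-2-enoate F6, made from ethyl acetoacetate (aqueous Me4NOH, Tf2O), gives ethyl (2E)-5-[(1S,2R)-1,2-dihydroxy-2,6,6-trimethylcyclohexyl]-3-methylpent-2-en-4-ynoate F7. NaAlH2(OCH2CH2OMe)2 in THF then reduces the ester and, by hydroxyl-directed trans-hydroalumination, the triple bond to the E-alkene, giving 26.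

**Further compounds**

F1 | step 5 | (4R,6R)-1-[(3E)-5-{[tert-butyl(dimethyl)silyl]oxy}-3-methylpent-3-en-1-yn-1-yl]-2,2,6-trimethylcyclohexane-1,4-diol (C1 epimers) | CC(C)(C)[Si](C)(C)OC/C=C(C)/C#CC1(O)[C@H](C)C[C@@H](O)CC1(C)C
F2 | step 5 | (1R,5R)-4-[(3E)-5-{[tert-butyl(dimethyl)silyl]oxy}-3-methylpent-3-en-1-yn-1-yl]-4-hydroxy-3,3,5-trimethylcyclohexyl acetate (C4 epimers) | CC(C)(C)[Si](C)(C)OC/C=C(C)/C#CC1(O)[C@H](C)C[C@@H](OC(C)=O)CC1(C)C
F3 | step 7 | (1R)-4-[(3E)-5-{[tert-butyl(dimethyl)silyl]oxy}-3-methylpent-3-en-1-yn-1-yl]-3,5,5-trimethylcyclohex-3-en-1-yl (2S)-methoxy(phenyl)acetate | CC1=C(C#C/C(C)=C/CO[Si](C)(C)C(C)(C)C)C(C)(C)C[C@H](OC(=O)[C@@H](OC)c2ccccc2)C1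
F4 | step 17 | (1S,6S)-1-ethynyl-2,2,6-trimethyl-7-oxabicyclo[4.1.0]heptane | C#C[C@@]12C(C)(C)CCC[C@]1(C)O2
F5 | step 17 | (1S,2R)-1-ethynyl-2,6,6-trimethylcyclohexane-1,2-diol | C#C[C@@]1(O)C(C)(C)CCC[C@@]1(C)O
F6 | step 17 | ethyl (2E)-3-{[(trifluoromethyl)sulfonyl]oxy}but-2-enoate | CCOC(=O)/C=C(C)/OS(=O)(=O)C(F)(F)F
F7 | step 17 | ethyl (2E)-5-[(1S,2R)-1,2-dihydroxy-2,6,6-trimethylcyclohexyl]-3-methylpent-2-en-4-ynoate | CCOC(=O)/C=C(C)/C#C[C@@]1(O)C(C)(C)CCC[C@@]1(C)O
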